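The hexadecanoyl chain is disconnected between C6 and C7, two plain methylene carbons that lie five bonds beyond the ester carbonyl C1 and are remote from the benzylic CH2–O of ring A. A room-temperature B-alkyl Suzuki–Miyaura coupling joins B-decyl-9-BBN, made in the flask from dec-1-ene, to the 6-bromohexanoate of the fully assembled diaryl ether, so that the complete C16 ester appears in one operation and only the primary C–Br bond reacts. The precursor carries both phenols (ring A C3–OH, ring B OH) as MOM ethers; its diaryl ether arises from a copper-catalysed O-arylation of a ring A 2-hydroxybenzyl alcohol with a ring B aryl bromide.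

Key step: step 7

Remark: the target has no stereocentre and no stereogenic double bond, so no stereochemical control is required anywhere in the route.

Step 1
Reactants: 1 3-bromo-2-hydroxy-5-methoxybenzaldehyde
Product: 2 2,3-dihydroxy-5-methoxybenzaldehyde
Conditions: NaOH (aq), Cu powder (cat.), reflux, N2 (degassed); then HCl
Reagents that add atoms: sodium hydroxide, [Na+].[OH-]
Why: Ullmann-type copper-catalysed hydroxylation in which the ortho-phenoxide assists exchange of the C3–Br bond for C3–OH (the classical conversion of 5-bromovanillin into 5-hydroxyvanillin), while the phenoxide form protects the aldehyde from Cannizzaro reaction.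

Step 2
Reactants: 2 2,3-dihydroxy-5-methoxybenzaldehyde
Product: 3 2-hydroxy-5-methoxy-3-(methoxymethoxy)benzaldehyde
Conditions: NaH (2.2 equiv), THF/DMF, 0 °C; MOMCl (1.0 equiv), 0 °C to rt; aq NH4Cl
Reagents that add atoms: chloromethyl methyl ether (MOMCl), COCCl
Why: Williamson etherification of the dianion, in which the O3 phenoxide (not conjugated with the formyl group) is far more nucleophilic than the chelated, carbonyl-conjugated O2 phenoxide, so one equivalent of MOMCl should go to O3, as is known for 2,3-dihydroxybenzaldehyde dianions.

Step 3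
Reactants: 3 2-hydroxy-5-methoxy-3-(methoxymethoxy)benzaldehyde
Product: 4 2-(hydroxymethyl)-4-methoxy-6-(methoxymethoxy)phenol
Conditions: NaBH4, THF/MeOH, 0 °C; aq NH4Cl
Reagents that add atoms: none
Why: Borohydride reduction of the aldehyde to the primary benzylic alcohol, which leaves the MOM and methyl ethers untouched and turns the deactivated salicylaldehyde into an electron-rich phenol suited to O-arylation.

Step 4
Reactants: 5 3-bromo-5-methylphenol
Product: 6 1-bromo-3-(methoxymethoxy)-5-methylbenzene
Conditions: NaH, THF, 0 °C; MOMCl, 0 °C to rt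
Reagents that add atoms: chloromethyl methyl ether (MOMCl), COCCl
Why: Williamson-type O-alkylation of the sodium phenoxide masks the ring B phenol so that the aryl bromide cannot condense with itself in the copper coupling and the oxygen stays inert in the later steps.

Step 5
Reactants: 4 2-(hydroxymethyl)-4-methoxy-6-(methoxymethoxy)phenol; 6 1-bromo-3-(methoxymethoxy)-5-methylbenzene
Product: 7 [5-methoxy-3-(methoxymethoxy)-2-[3-(methoxymethoxy)-5-methylphenoxy]phenyl]methanol
Conditions: CuI (10 mol%), picolinic acid (20 mol%), K3PO4, DMSO, 100 °C, Ar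
Reagents that add atoms: none
Why: Ullmann-type Cu(I)/picolinic acid diaryl ether synthesis, a system that accepts di-ortho-substituted phenols; only the phenoxide, not the un-ionised primary alcohol, binds copper and is arylated by the unhindered aryl bromide.

Step 6
Reactants: 7 [5-methoxy-3-(methoxymethoxy)-2-[3-(methoxymethoxy)-5-methylphenoxy]phenyl]methanol; 8 6-bromohexanoic acid
Product: 9 [5-methoxy-3-(methoxymethoxy)-2-[3-(methoxymethoxy)-5-methylphenoxy]phenyl]methyl 6-bromohexanoate
Conditions: EDC·HCl, DMAP (cat.), CH2Cl2, 0 °C to rt
Reagents that add atoms: none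
Why: Steglich esterification, in which the acyl-DMAP species acylates the only free hydroxyl (the primary benzylic alcohol) and the primary alkyl bromide is inert.

Step 7
Reactants: 9 [5-methoxy-3-(methoxymethoxy)-2-[3-(methoxymethoxy)-5-methylphenoxy]phenyl]methyl 6-bromohexanoate; 10 dec-1-ene
Product: 12 [5-methoxy-3-(methoxymethoxy)-2-[3-(methoxymethoxy)-5-methylphenoxy]phenyl]methyl hexadecanoate, via B-decyl-9-BBN 11 (not isolated)
Conditions: 10, 9-BBN-H, THF, rt; then 9, Pd(OAc)2 (4 mol%), PCy3 (8 mol%), K3PO4·H2O, THF, rt
Reagents that add atoms: none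
Why: B-alkyl Suzuki–Miyaura coupling of an unactivated primary alkyl bromide: anti-Markovnikov hydroboration of dec-1-ene gives the primary borane 11, Pd(0)/PCy3 adds to the C6–Br bond of 9 by an SN2-type oxidative addition, the hydroxide-activated borate transfers its primary decyl group in preference to the secondary bicyclic B–C bonds, and reductive elimination forms the C6–C7 bond. The closest known reaction type is the room-temperature Pd(OAc)2/PCy3/K3PO4·H2O coupling of β-hydrogen-bearing primary alkyl bromides with B-alkyl-9-BBN reagents, which tolerates esters and ethers. No ring is closed and no stereocentre is created. The step needs chemoselectivity for the C(sp3)–Br bond over the benzylic C–O bond and the carbonyl of the ester, and reductive elimination must outrun β-hydride elimination; the bulky electron-rich PCy3, the room-temperature conditions (benzylic carboxylates add to Pd(0) only on heating) and the five-bond distance of C6 from C1 should secure this, while the MOM ethers keep the phenols from being deprotonated by phosphate and O-alkylated by the bromide.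

Step 8
Reactants: 12 [5-methoxy-3-(methoxymethoxy)-2-[3-(methoxymethoxy)-5-methylphenoxy]phenyl]methyl hexadecanoate
Product: 13 betaethrin H, [3-hydroxy-2-(3-hydroxy-5-methylphenoxy)-5-methoxyphenyl]methyl hexadecanoate
Conditions: ZnBr2, n-PrSH, CH2Cl2, 0 °C to rt
Reagents that add atoms: none
Why: Lewis acid/soft nucleophile cleavage of aryl MOM ethers, in which ZnBr2 activates the acetal and propanethiol traps the methoxymethyl cation within minutes, so that the benzylic ester, the aryl methyl ether and the electron-rich rings should not be attacked.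

Compound list
1 | 3-bromo-2-hydroxy-5-methoxybenzaldehyde | O=Cc1cc(OC)cc(Br)c1O | starting material
2 | 2,3-dihydroxy-5-methoxybenzaldehyde | O=Cc1cc(OC)cc(O)c1O | intermediate
3 | 2-hydroxy-5-methoxy-3-(methoxymethoxy)benzaldehyde | O=Cc1cc(OC)cc(OCOC)c1O | intermediate
4 | 2-(hydroxymethyl)-4-methoxy-6-(methoxymethoxy)phenol | OCc1cc(OC)cc(OCOC)c1O | intermediate
5 | 3-bromo-5-methylphenol | Cc1cc(O)cc(Br)c1 | starting material
6 | 1-bromo-3-(methoxymethoxy)-5-methylbenzene | Cc1cc(Br)cc(OCOC)c1 | intermediate
7 | [5-methoxy-3-(methoxymethoxy)-2-[3-(methoxymethoxy)-5-methylphenoxy]phenyl]methanol | OCc1cc(OC)cc(OCOC)c1Oc1cc(C)cc(OCOC)c1 | intermediate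
8 | 6-bromohexanoic acid | OC(=O)CCCCCBr | starting material
9 | [5-methoxy-3-(methoxymethoxy)-2-[3-(methoxymethoxy)-5-methylphenoxy]phenyl]methyl 6-bromohexanoate | BrCCCCCC(=O)OCc1cc(OC)cc(OCOC)c1Oc1cc(C)cc(OCOC)c1 | intermediate
10 | dec-1-ene | C=CCCCCCCCC | starting material
11 | B-decyl-9-borabicyclo[3.3.1]nonane (B-decyl-9-BBN) | CCCCCCCCCCB1C2CCCC1CCC2 | intermediate
12 | [5-methoxy-3-(methoxymethoxy)-2-[3-(methoxymethoxy)-5-methylphenoxy]phenyl]methyl hexadecanoate | CCCCCCCCCCCCCCCC(=O)OCc1cc(OC)cc(OCOC)c1Oc1cc(C)cc(OCOC)c1 | intermediate
13 | betaethrin H, [3-hydroxy-2-(3-hydroxy-5-methylphenoxy)-5-methoxyphenyl]methyl hexadecanoate | CCCCCCCCCCCCCCCC(=O)OCc1cc(OC)cc(O)c1Oc1cc(C)cc(O)c1 | target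

Total step count: 8. Longest linear sequence: 7 steps (steps 1, 2, 3, 5, 6, 7, 8).

Steps most likely to fail

Step 7. β-Hydride elimination or protodehalogenation of the alkylpalladium intermediate, or competing oxidative addition into the benzylic C–O bond of the ester, could erode the coupling. The fallback sets out from 7 and comes back at 12, and it forms the same C6–C7 bond by olefin metathesis. Alcohol 7 would be esterified (EDC, DMAP, CH2Cl2) with hept-6-enoic acid to give [5-methoxy-3-(methoxymethoxy)-2-[3-(methoxymethoxy)-5-methylphenoxy]phenyl]methyl hept-6-enoate F1. Cross-metathesis of this ester with excess undec-1-ene (Grubbs second-generation catalyst, CH2Cl2, 40 °C) should give [5-methoxy-3-(methoxymethoxy)-2-[3-(methoxymethoxy)-5-methylphenoxy]phenyl]methyl (E)-hexadec-6-enoate F2, expected as an E/Z mixture with the E isomer drawn. Diimide reduction (2-nitrobenzenesulfonylhydrazide, Et3N, CH2Cl2, rt) should then saturate the C6=C7 bond without hydrogenolysis of the benzylic ester and give 12.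

Step 5. C–O bond formation at the di-ortho-substituted phenoxide may be slow, and oxidation of the electron-rich phenol may compete. The fallback sets out from 3 and 6 and comes back at 7; it uses an oxidative Cu(II) coupling of a boron reagent at the aldehyde stage. Bromide 6 would be converted by bromine–lithium exchange (n-BuLi, THF, −78 °C), B(OiPr)3 and a mild aqueous work-up into [3-(methoxymethoxy)-5-methylphenyl]boronic acid F3. Chan–Lam coupling of phenol 3 with this boronic acid (Cu(OAc)2, pyridine, 4 Å MS, CH2Cl2, air, rt) should give 5-methoxy-3-(methoxymethoxy)-2-[3-(methoxymethoxy)-5-methylphenoxy]benzaldehyde F4, and NaBH4 reduction (THF/MeOH, 0 °C) would then give 7.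

Step 2. Discrimination between the two phenoxide oxygens may be incomplete, or double alkylation may occur. The fallback sets out from 2 and comes back at 3; it protects both oxygens and then removes one selectively. Catechol 2 would be converted with excess MOMCl and iPr2NEt (CH2Cl2) into 5-methoxy-2,3-bis(methoxymethoxy)benzaldehyde F5. Chelation-controlled cleavage with MgBr2·OEt2 (Et2O/toluene, rt), in which magnesium is held between the formyl oxygen and O2, should remove only the MOM group ortho to the aldehyde and give 3.

Further compounds
F1 | step 7 | [5-methoxy-3-(methoxymethoxy)-2-[3-(methoxymethoxy)-5-methylphenoxy]phenyl]methyl hept-6-enoate | C=CCCCCC(=O)OCc1cc(OC)cc(OCOC)c1Oc1cc(C)cc(OCOC)c1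
F2 | step 7 | [5-methoxy-3-(methoxymethoxy)-2-[3-(methoxymethoxy)-5-methylphenoxy]phenyl]methyl (E)-hexadec-6-enoate | CCCCCCCCC/C=C/CCCCC(=O)OCc1cc(OC)cc(OCOC)c1Oc1cc(C)cc(OCOC)c1
F3 | step 5 | [3-(methoxymethoxy)-5-methylphenyl]boronic acid | Cc1cc(OCOC)cc(B(O)O)c1
F4 | step 5 | 5-methoxy-3-(methoxymethoxy)-2-[3-(methoxymethoxy)-5-methylphenoxy]benzaldehyde | O=Cc1cc(OC)cc(OCOC)c1Oc1cc(C)cc(OCOC)c1
F5 | step 2 | 5-methoxy-2,3-bis(methoxymethoxy)benzaldehyde | O=Cc1cc(OC)cc(OCOC)c1OCOC
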